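**Retrosynthetic overview**
1. Target 13 is two trans-2,3-disubstituted 5,7-dihydroxychroman-4-ones joined C3–C3''. Its chain C2–C3(C4=O)–C3''(C4''=O)–C2'' is the 8,8'-dimer of two 4-oxygenated cinnamic acids. The (3R,3''R) pair is the bridgehead pair C1/C5 of a cis-fused 2,6-diaryl-3,7-dioxabicyclo[3.3.0]octane-4,8-dione.
2. Pyranone rings C and C'' are cut last at O1–C2 and O1''–C2'' (benzylic cation plus ortho phenol), giving bis(gamma-hydroxy aryl ketone) 11.
3. 11 is cut at C4–C4a and C4''–C4a'' into dilactone 6 and two 2,4,6-tris(methoxymethoxy)phenyllithium units 9; rings A and A'' come intact from phloroglucinol.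
4. 6 comes from the oxidative 8,8'-dimer of p-coumaric acid by monomethylation of one of two homotopic phenols, MOM protection and resolution.
5. Ring order: the two sacrificial lactone rings (step 1), then rings C and C'' together (step 7); rings A, A'', B and B'' are bought in.

Key step: step 6

Remark: racemic compounds 2–5 are drawn as the enantiomer that is carried on; which fraction of step 4 is the (1R,2R,5R,6R) enantiomer must be assigned independently (ECD or anomalous-dispersion X-ray); 11 is written as the open hydroxy ketone although it may sit partly as lactols, which converge in step 7.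

**Step 1**
Reactants: 1 p-coumaric acid (2 equiv)
Product: 3 racemic exo,exo-2,6-bis(4-hydroxyphenyl)-3,7-dioxabicyclo[3.3.0]octane-4,8-dione [rac-(1R,2R,5R,6R)], via bis(quinone methide) diacid 2 (not isolated)
Conditions: FeCl3 (2.2 equiv, aqueous, added over 4 h), acetone–H2O, rt
Reagents that add atoms: none
Why: One-electron oxidation of the phenol by FeCl3 gives a phenoxy radical with spin density at C8, two of which couple C8–C8' (biomimetic oxidative dehydrodimerization of a 4-hydroxycinnamic acid) to 2, and each carboxylic acid then adds to the quinone methide of the other half; only the like C8/C8' pair can close to the cis-fused bicycle and each aryl group settles on the exo face, the product being racemic.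

**Step 2**
Reactants: 3 racemic diphenol dilactone
Product: 4 racemic exo,exo-2-(4-hydroxyphenyl)-6-(4-methoxyphenyl)-3,7-dioxabicyclo[3.3.0]octane-4,8-dione
Conditions: CH2N2 (1.0 equiv, titrated Et2O solution), THF–MeOH, 0 °C to rt; chromatography, recovered 3 recycled
Reagents that add atoms: diazomethane, C=[N+]=[N-]
Why: Diazomethane O-methylates a phenol without base (proton transfer, then SN2 on the methyldiazonium ion), so the base-labile 4-hydroxybenzylic lactone is not opened through a quinone methide, and because the C2 axis exchanges the two phenols, either one gives the same mono-ether, limited only by statistics.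

**Step 3**
Reactants: 4 racemic monomethyl ether
Product: 5 racemic exo,exo-2-(4-methoxyphenyl)-6-[4-(methoxymethoxy)phenyl]-3,7-dioxabicyclo[3.3.0]octane-4,8-dione
Conditions: MOMCl (1.5 equiv), iPr2NEt (2 equiv), CH2Cl2, 0 °C to rt
Reagents that add atoms: chloromethyl methyl ether (MOMCl), COCCl
Why: O-Alkylation of the remaining phenol by chloromethyl methyl ether under a hindered amine base (methoxymethyl ether formation) is fast at 0 °C and leaves the lactones and the enolizable bridgehead carbons alone.

**Step 4**
Reactants: 5 racemic methyl/MOM dilactone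
Product: 6 (1R,2R,5R,6R)-2-(4-methoxyphenyl)-6-[4-(methoxymethoxy)phenyl]-3,7-dioxabicyclo[3.3.0]octane-4,8-dione
Conditions: preparative SFC, amylose tris(3,5-dimethylphenylcarbamate) stationary phase, CO2–MeOH
Reagents that add atoms: none
Why: Resolution by chromatography on a chiral stationary phase separates the enantiomers of the rigid, neutral dilactone without making or breaking a bond, so the relative configuration of step 1 is kept and the (1R,2R,5R,6R) fraction carries the (R,R) bridgeheads that become C3 and C3''.

**Step 5**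
Reactants: 7 phloroglucinol
Product: 8 1,3,5-tris(methoxymethoxy)benzene
Conditions: MOMCl (3.6 equiv), iPr2NEt (4.5 equiv), DMF, 0 °C to rt
Reagents that add atoms: chloromethyl methyl ether (MOMCl), COCCl
Why: Threefold O-alkylation of phloroglucinol with chloromethyl methyl ether and amine base (methoxymethyl ether formation) gives the symmetric tris-ether, the hard electrophile reacting at oxygen and not at carbon.

**Step 6**
Reactants: 6 (1R,2R,5R,6R)-dilactone (1 equiv); 8 1,3,5-tris(methoxymethoxy)benzene (2.5 equiv)
Product: 11 (1R,2R,3R,4R)-1-(4-methoxyphenyl)-4-[4-(methoxymethoxy)phenyl]-2,3-bis[2,4,6-tris(methoxymethoxy)benzoyl]butane-1,4-diol, via 2,4,6-tris(methoxymethoxy)phenyllithium 9 (not isolated), via dilithium bis(lactolate) 10 (not isolated)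
Conditions: 8, n-BuLi (2.4 equiv, kept below the amount of 8), THF, 0 °C, 1 h; then 6 in THF, −78 °C, 2 h; AcOH in THF at −78 °C, then aq NaHCO3
Reagents that add atoms: none
Why: Directed ortho-lithiation of 8, in which all three ring positions are equivalent, gives aryllithium 9, which adds to each lactone carbonyl of 6 (nucleophilic acyl addition) to give lithium lactolate 10; protonation and collapse of the lactols on work-up open both five-membered rings to the bis(gamma-hydroxy aryl ketone) 11, forming C4–C4a and C4''–C4a''. The closest known reaction type is the single addition of aryllithiums, 2,6-dialkoxyaryllithiums included, to gamma- and delta-lactones (as in C-aryl glycoside synthesis from sugar lactones), which stops at the lactol or hydroxy ketone. No ring is closed in this step; two lactone rings are opened. No stereocentre is created in 11 (the two hemiketal carbons of 10 are transient), and the four existing ones, including the (R,R) bridgehead pair that becomes C3/C3'', stay untouched as long as no enolate forms. The step needs addition over alpha-deprotonation (which would trigger beta-elimination of the lactone carboxylate to an arylidene lactone) and mono- over double addition: −78 °C, the modest basicity of an aryllithium and the two ortho methoxymethoxy groups, which chelate lithium in 10 and block a second aryl transfer, should secure both, and the cold acetic acid quench prevents retro-aldol cleavage of the beta-alkoxide.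

**Step 7**
Reactants: 11 bis(gamma-hydroxy aryl ketone)
Product: 13 (2S,3R)-3-[(2S,3R)-5,7-dihydroxy-2-(4-hydroxyphenyl)-4-oxochroman-3-yl]-5,7-dihydroxy-2-(4-methoxyphenyl)chroman-4-one, via MOM-free bis(hydroxy ketone) 12 (not isolated)
Conditions: 3 M aq HCl–MeOH (1:4), 55 °C
Reagents that add atoms: none
Why: Methanolic HCl cleaves the seven methoxymethyl acetals (acetal exchange to dimethoxymethane) and ionizes the two para-oxygenated benzylic alcohols, and each cation is captured by an ortho phenol of the aroyl group on the neighbouring carbon in a six-membered ring closure (acid-mediated cyclization of a 2'-hydroxy-beta-hydroxydihydrochalcone to a flavanone), the reversible O1–C2 bond formation placing each aryl group trans to the C3 substituent (2S and 2''S, controlled by the untouched 3R and 3''R centres), while the two ortho oxygens of each phloroglucinol ring are equivalent so no regiochemistry arises.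

**Compound list**
1 | p-coumaric acid, (E)-3-(4-hydroxyphenyl)prop-2-enoic acid | OC(=O)/C=C/c1ccc(O)cc1 | starting material
2 | rac-(2S,3S)-2,3-bis[(4-oxocyclohexa-2,5-dien-1-ylidene)methyl]butanedioic acid, the 8,8'-coupled bis(quinone methide) | OC(=O)[C@@H](C=C1C=CC(=O)C=C1)[C@@H](C(O)=O)C=C1C=CC(=O)C=C1 | intermediate (not isolated)
3 | rac-(1R,2R,5R,6R)-2,6-bis(4-hydroxyphenyl)-3,7-dioxabicyclo[3.3.0]octane-4,8-dione (cis-fused, aryl groups exo) | Oc1ccc([C@@H]2OC(=O)[C@@H]3[C@H]2C(=O)O[C@H]3c2ccc(O)cc2)cc1 | intermediate
4 | rac-(1R,2R,5R,6R)-2-(4-hydroxyphenyl)-6-(4-methoxyphenyl)-3,7-dioxabicyclo[3.3.0]octane-4,8-dione | COc1ccc([C@@H]2OC(=O)[C@@H]3[C@H]2C(=O)O[C@H]3c2ccc(O)cc2)cc1 | intermediate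
5 | rac-(1R,2R,5R,6R)-2-(4-methoxyphenyl)-6-[4-(methoxymethoxy)phenyl]-3,7-dioxabicyclo[3.3.0]octane-4,8-dione | COc1ccc([C@@H]2OC(=O)[C@@H]3[C@H]2C(=O)O[C@H]3c2ccc(OCOC)cc2)cc1 | intermediate
6 | (1R,2R,5R,6R)-2-(4-methoxyphenyl)-6-[4-(methoxymethoxy)phenyl]-3,7-dioxabicyclo[3.3.0]octane-4,8-dione, single enantiomer | COc1ccc([C@@H]2OC(=O)[C@@H]3[C@H]2C(=O)O[C@H]3c2ccc(OCOC)cc2)cc1 | intermediate
7 | phloroglucinol, benzene-1,3,5-triol | Oc1cc(O)cc(O)c1 | starting material
8 | 1,3,5-tris(methoxymethoxy)benzene | COCOc1cc(OCOC)cc(OCOC)c1 | intermediate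
9 | 2,4,6-tris(methoxymethoxy)phenyllithium | [Li]c1c(OCOC)cc(OCOC)cc1OCOC | intermediate (not isolated)
10 | dilithium bis(lactolate) from double addition of 9 to 6 (hemiketal carbons undefined) | COc1ccc([C@@H]2OC(O[Li])(c4c(OCOC)cc(OCOC)cc4OCOC)[C@@H]3[C@H]2C(O[Li])(c4c(OCOC)cc(OCOC)cc4OCOC)O[C@H]3c2ccc(OCOC)cc2)cc1 | intermediate (not isolated)
11 | (1R,2R,3R,4R)-1-(4-methoxyphenyl)-4-[4-(methoxymethoxy)phenyl]-2,3-bis[2,4,6-tris(methoxymethoxy)benzoyl]butane-1,4-diol | COc1ccc([C@H](O)[C@H](C(=O)c2c(OCOC)cc(OCOC)cc2OCOC)[C@@H](C(=O)c2c(OCOC)cc(OCOC)cc2OCOC)[C@@H](O)c2ccc(OCOC)cc2)cc1 | intermediate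
12 | (1R,2R,3R,4R)-1-(4-hydroxyphenyl)-4-(4-methoxyphenyl)-2,3-bis(2,4,6-trihydroxybenzoyl)butane-1,4-diol | COc1ccc([C@H](O)[C@H](C(=O)c2c(O)cc(O)cc2O)[C@@H](C(=O)c2c(O)cc(O)cc2O)[C@@H](O)c2ccc(O)cc2)cc1 | intermediate (not isolated)
13 | (2S,3R)-3-[(2S,3R)-5,7-dihydroxy-2-(4-hydroxyphenyl)-4-oxochroman-3-yl]-5,7-dihydroxy-2-(4-methoxyphenyl)chroman-4-one | COc1ccc([C@H]2Oc3cc(O)cc(O)c3C(=O)[C@@H]2[C@H]2C(=O)c3c(O)cc(O)cc3O[C@@H]2c2ccc(O)cc2)cc1 | target

**Step count**
Total: 7 steps. Longest linear sequence: 6 steps (steps 1, 2, 3, 4, 6, 7).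

**Steps most likely to fail**

Step 6. The aryllithium may deprotonate the lactone alpha-carbons, after which beta-elimination of the carboxylate destroys the bicycle and the C3/C3'' configuration, or the second addition may stall. The fallback changes the acyl donor from a lactone to an acyclic Weinreb amide and sets out from 6. Aminolysis of both lactones with Me2AlN(OMe)Me (from AlMe3 and MeNH(OMe)·HCl, CH2Cl2, 0 °C) gives the bis(N-methoxy-N-methylamide) diol F1. It is silylated at once (TBSOTf, 2,6-lutidine, CH2Cl2, −78 °C) to the bis(tert-butyldimethylsilyl ether) F2 so that it cannot relactonize. Aryllithium 9 (THF, −78 to −40 °C) then adds once to each amide through the chelated tetrahedral intermediate to give the bis(aryl ketone) bis(silyl ether) F3. HF·pyridine in THF–pyridine removes the two silyl groups, and the fallback comes back to the route at 11.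

Step 7. The benzylic cations may lose the C3 proton (E1 to an alpha-substituted chalcone) or the ketones may enolize, scrambling C3/C3''. The 1,4-diketone and gamma-hydroxy ketone arrays may also divert into furan or cyclic ketal formation before the pyranone rings close. The fallback replaces the cationic closure by a stereospecific Mitsunobu etherification and sets out from 6.
- Purchased 1,3,5-tris(benzyloxy)benzene is brominated (NBS, CH2Cl2, 0 °C) to 2-bromo-1,3,5-tris(benzyloxy)benzene F4.
- Bromine–lithium exchange (n-BuLi, THF, −78 °C) gives 2,4,6-tris(benzyloxy)phenyllithium F5, which is added to 6 as in step 6 to give the hexabenzyl diol diketone F6.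
- Neutral hydrogenolysis (H2, Pd/C, EtOAc, rt) frees the six phenols and keeps the benzylic alcohols and the one MOM ether, giving the hexaphenol diol F7.
- PPh3 and DIAD (THF, 0 °C) close both rings by SN2 attack of an ortho phenol on each activated carbinol; inversion of the two (R)-carbinol carbons gives the 2S and 2''S trans rings directly, as the mono-MOM bis(flavanone) F8.
- HCl in MeOH at rt removes the last MOM group, and the fallback comes back to the route at 13.

Step 1. Phenoxy radicals of p-coumaric acid also couple at the free ortho positions and at oxygen and can oligomerize, so the 8,8'-dilactone may form only as a minor component. No numbered compound other than 1 lies ahead of this step, so the fallback sets out from two purchased compounds, N,N,N',N'-tetramethylsuccinamide and 4-(methoxymethoxy)benzaldehyde, and builds the same skeleton by ionic C–C bond formation. The dilithium dienolate of the diamide (LDA, 2.2 equiv, THF, −78 °C) adds to two equivalents of the aldehyde to give the bis(beta-hydroxy amide) F9 as a diastereomer mixture. HCl in MeOH–H2O–dioxane at 60 °C removes the MOM groups and lactonizes each benzylic position onto the gamma-amide of the other half with loss of dimethylamine. The like-configured isomers funnel to the exo,exo dilactone through the reversible 4-hydroxybenzylic cation, and the fallback comes back to the route at 3.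

**Further compounds**
F1 | step 6 | (2R,3R)-2-[(R)-hydroxy(4-methoxyphenyl)methyl]-3-{(R)-hydroxy[4-(methoxymethoxy)phenyl]methyl}-N1,N4-dimethoxy-N1,N4-dimethylbutanediamide | COc1ccc([C@H](O)[C@H](C(=O)N(C)OC)[C@@H](C(=O)N(C)OC)[C@@H](O)c2ccc(OCOC)cc2)cc1
F2 | step 6 | bis(tert-butyldimethylsilyl ether) of F1 | COc1ccc([C@H](O[Si](C)(C)C(C)(C)C)[C@H](C(=O)N(C)OC)[C@@H](C(=O)N(C)OC)[C@@H](O[Si](C)(C)C(C)(C)C)c2ccc(OCOC)cc2)cc1
F3 | step 6 | bis(tert-butyldimethylsilyl ether) of 11 | COc1ccc([C@H](O[Si](C)(C)C(C)(C)C)[C@H](C(=O)c2c(OCOC)cc(OCOC)cc2OCOC)[C@@H](C(=O)c2c(OCOC)cc(OCOC)cc2OCOC)[C@@H](O[Si](C)(C)C(C)(C)C)c2ccc(OCOC)cc2)cc1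
F4 | step 7 | 2-bromo-1,3,5-tris(benzyloxy)benzene | Brc1c(OCc2ccccc2)cc(OCc2ccccc2)cc1OCc1ccccc1
F5 | step 7 | 2,4,6-tris(benzyloxy)phenyllithium | [Li]c1c(OCc2ccccc2)cc(OCc2ccccc2)cc1OCc1ccccc1
F6 | step 7 | (1R,2R,3R,4R)-1-(4-methoxyphenyl)-4-[4-(methoxymethoxy)phenyl]-2,3-bis[2,4,6-tris(benzyloxy)benzoyl]butane-1,4-diol | COc1ccc([C@H](O)[C@H](C(=O)c2c(OCc3ccccc3)cc(OCc3ccccc3)cc2OCc2ccccc2)[C@@H](C(=O)c2c(OCc3ccccc3)cc(OCc3ccccc3)cc2OCc2ccccc2)[C@@H](O)c2ccc(OCOC)cc2)cc1
F7 | step 7 | (1R,2R,3R,4R)-1-(4-methoxyphenyl)-4-[4-(methoxymethoxy)phenyl]-2,3-bis(2,4,6-trihydroxybenzoyl)butane-1,4-diol | COc1ccc([C@H](O)[C@H](C(=O)c2c(O)cc(O)cc2O)[C@@H](C(=O)c2c(O)cc(O)cc2O)[C@@H](O)c2ccc(OCOC)cc2)cc1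
F8 | step 7 | 4-(methoxymethyl) ether of 13 at the hydroxyphenyl ring | COc1ccc([C@H]2Oc3cc(O)cc(O)c3C(=O)[C@@H]2[C@H]2C(=O)c3c(O)cc(O)cc3O[C@@H]2c2ccc(OCOC)cc2)cc1
F9 | step 1 | 2,3-bis{hydroxy[4-(methoxymethoxy)phenyl]methyl}-N,N,N',N'-tetramethylbutanediamide (diastereomer mixture) | COCOc1ccc(C(O)C(C(=O)N(C)C)C(C(=O)N(C)C)C(O)c2ccc(OCOC)cc2)cc1
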